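**Strategy**

The farnesyl chain on C6 of ring A is cut between C5′ (CH2) and C6′ (vinyl CH). The key step exploits the C4′–C5′ ethano link between the two E-trisubstituted olefins C2′=C3′ and C6′=C7′: 9-BBN hydroborates only the terminal vinyl group of a 3-methylpenta-2,4-dienyl side chain, placing boron on C5′, and B-alkyl Suzuki coupling with an E-alkenyl iodide made by alkyne methylalumination forges C5′–C6′ with both geometries retained. The precursor is a symmetric ring A phenol carrying a conjugated diene, not a 1,5-diene. Ring C is then built on the single free phenol oxygen, and C2 is set by rhodium-catalysed asymmetric aryl addition to the chromone.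

Key step: step 7

Remark: primed locants number the farnesyl chain from the carbon bonded to C6 of ring A; the (S)-biaryl bisphosphine of step 13 is assumed to give the 2S product by the facial sense known for cyclic enones, and its antipode would be used otherwise.

**Route**

Step 1
Reactants: 1 phloroglucinol
Product: 2 3,5-bis(methoxymethoxy)phenol
Conditions: NaH (2.0 equiv), MOMCl (2.0 equiv), DMF, 0 °C → rt; chromatography
Reagents that add atoms: chloromethyl methyl ether (COCCl)
Why: Stoichiometrically limited Williamson O-alkylation (MOM protection) should give the bis-ether as the main part of a statistical mixture, leaving one free hydroxyl that later becomes O1 and so fixes the ring A regiochemistry.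

Step 2
Reactants: 3 (2E)-3-methylpent-2-en-4-yn-1-ol
Product: 4 (2E)-3-methylpenta-2,4-dien-1-ol
Conditions: H2 (1 atm), Pd/CaCO3 poisoned with Pb(OAc)2 (Lindlar), quinoline, EtOAc, rt, stopped at 1 equiv uptake
Reagents that add atoms: none
Why: Lindlar semi-hydrogenation of the terminal alkyne should stop at the vinyl group and leave the E trisubstituted olefin (the later C2′=C3′) untouched.

Step 3
Reactants: 4 (2E)-3-methylpenta-2,4-dien-1-ol
Product: 5 (3E)-5-bromo-3-methylpenta-1,3-diene
Conditions: PBr3 (0.4 equiv), Et2O, −20 °C; used at once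
Reagents that add atoms: phosphorus tribromide (BrP(Br)Br)
Why: SN2 bromination of the primary allylic alcohol through its phosphite ester at low temperature should keep the E geometry, and the bromide is not stored.

Step 4
Reactants: 2 3,5-bis(methoxymethoxy)phenol; 5 (3E)-5-bromo-3-methylpenta-1,3-diene
Product: 7 4-[(2E)-3-methylpenta-2,4-dien-1-yl]-3,5-bis(methoxymethoxy)phenol, via dilithio species 6 (not isolated)
Conditions: n-BuLi (2.2 equiv), TMEDA, THF, 0 °C; CuBr·SMe2 (10 mol%), then 5, −78 → 0 °C; then H2O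
Reagents that add atoms: none
Why: Directed ortho-metalation of the lithium phenoxide should occur at C4, the only site flanked by two methoxymethoxy groups, and copper-catalysed SN2 allylation at the primary bromide carbon should carry the E-diene over unchanged, attack at the far diene terminus giving the same constitution because the 3-methylpentadienyl unit is symmetric.

Step 5
Reactants: 8 5-bromo-2-methylpent-2-ene
Product: 9 6-methylhept-5-en-1-yne
Conditions: LiC≡CH·H2NCH2CH2NH2, DMSO, 10 °C → rt
Reagents that add atoms: lithium acetylide ethylenediamine complex ([Li]C#C.NCCN)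
Why: Acetylide alkylation by SN2 displacement at the unhindered primary homoallylic bromide.

Step 6
Reactants: 9 6-methylhept-5-en-1-yne
Product: 11 (1E)-1-iodo-2,6-dimethylhepta-1,5-diene, via alkenylalane 10 (not isolated)
Conditions: AlMe3 (2 equiv), Cp2ZrCl2 (20 mol%), CH2Cl2, rt; then I2, THF, −30 → 0 °C
Reagents that add atoms: trimethylaluminium (C[Al](C)C); iodine ([I][I])
Why: Negishi zirconium-catalysed carboalumination adds methyl and aluminium syn across the terminal alkyne with aluminium at the terminus, and iodinolysis of the C–Al bond with retention sets the E geometry of C6′=C7′.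

Step 7
Reactants: 7 4-[(2E)-3-methylpenta-2,4-dien-1-yl]-3,5-bis(methoxymethoxy)phenol; 11 (1E)-1-iodo-2,6-dimethylhepta-1,5-diene
Product: 13 3,5-bis(methoxymethoxy)-4-[(2E,6E)-3,7,11-trimethyldodeca-2,6,10-trien-1-yl]phenol, via B-alkyl-9-BBN adduct 12 (not isolated)
Conditions: 9-BBN-H dimer (2.3 equiv B–H), THF, 0 °C → rt; then 3 M aq. NaOH, 11 (1.2 equiv), PdCl2(dppf) (5 mol%), AsPh3 (10 mol%), DMF, rt → 45 °C
Reagents that add atoms: none
Why: 9-BBN adds B–H syn and anti-Markovnikov to the monosubstituted C4′=C5′ olefin of the diene and places boron on terminal C5′, while the trisubstituted C2′=C3′ olefin is inert to this bulky borane at room temperature and one further equivalent is taken up by the phenol as an O–B bond that hydroxide cleaves again. Zerovalent palladium inserts into the C6′–I bond of 11 with retention, hydroxide turns the B-alkyl-9-BBN into a borate that hands the primary C5′ alkyl group to palladium, and reductive elimination forms the C5′–C6′ bond. The closest known reaction type is the B-alkyl Suzuki–Miyaura coupling of 9-BBN adducts with alkenyl iodides. No ring is closed and no stereocentre is formed; the E geometry of C2′=C3′ (from 3) and of C6′=C7′ (from step 6) must be kept, and neither olefin takes part in the bond-forming events. The step needs regioselective monohydroboration, secured by the steric demand of 9-BBN for the unsubstituted diene terminus, and reductive elimination faster than β-hydride elimination, secured by the wide-bite-angle dppf ligand.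

Step 8
Reactants: 13 3,5-bis(methoxymethoxy)-4-[(2E,6E)-3,7,11-trimethyldodeca-2,6,10-trien-1-yl]phenol
Product: 14 2-hydroxy-4,6-bis(methoxymethoxy)-5-[(2E,6E)-3,7,11-trimethyldodeca-2,6,10-trien-1-yl]benzaldehyde
Conditions: MgCl2, Et3N, (CH2O)n, MeCN, 75 °C
Reagents that add atoms: paraformaldehyde, as formaldehyde (C=O)
Why: Magnesium-mediated ortho-formylation (Casnati–Skattebøl) delivers formaldehyde only ortho to the phenoxide oxygen through a magnesium chelate, and since both ortho positions of the symmetric phenol are equivalent the future C4 carbon is placed between O1 and the 5-oxygen without ambiguity.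

Step 9
Reactants: 14 2-hydroxy-4,6-bis(methoxymethoxy)-5-[(2E,6E)-3,7,11-trimethyldodeca-2,6,10-trien-1-yl]benzaldehyde
Product: 15 1-{2-hydroxy-4,6-bis(methoxymethoxy)-5-[(2E,6E)-3,7,11-trimethyldodeca-2,6,10-trien-1-yl]phenyl}prop-2-yn-1-ol (racemic)
Conditions: HC≡CMgBr (3 equiv), THF, 0 °C → rt; then H2O (pH 7 buffer)
Reagents that add atoms: ethynylmagnesium bromide (C#C[Mg]Br)
Why: Grignard 1,2-addition to the aldehyde after the first equivalent has deprotonated the phenol, the carbinol centre being formed as a racemate that the next step removes.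

Step 10
Reactants: 15 1-{2-hydroxy-4,6-bis(methoxymethoxy)-5-[(2E,6E)-3,7,11-trimethyldodeca-2,6,10-trien-1-yl]phenyl}prop-2-yn-1-ol
Product: 18 5,7-bis(methoxymethoxy)-6-[(2E,6E)-3,7,11-trimethyldodeca-2,6,10-trien-1-yl]-4H-chromen-4-one, via ynone 16 (not isolated), via enaminone 17 (not isolated)
Conditions: MnO2 (15 equiv), CH2Cl2, rt; filter; Et2NH (1.5 equiv), EtOH, rt → 50 °C
Reagents that add atoms: none
Why: MnO2 oxidation of the benzylic propargylic alcohol gives the ynone, conjugate addition of diethylamine gives the enaminone, and 6-endo addition–elimination by the only free phenol oxygen (oxa-Michael/elimination) closes the pyranone ring with release of diethylamine.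

Step 11
Reactants: 19 5-bromobenzene-1,3-diol
Product: 20 1-bromo-3,5-bis(methoxymethoxy)benzene
Conditions: NaH (2.4 equiv), MOMCl (2.4 equiv), DMF, 0 °C → rt
Reagents that add atoms: chloromethyl methyl ether (COCCl)
Why: Williamson O-alkylation (MOM protection) of both phenoxides.

Step 12
Reactants: 20 1-bromo-3,5-bis(methoxymethoxy)benzene
Product: 23 [3,5-bis(methoxymethoxy)phenyl]boronic acid, via aryllithium 21 (not isolated), via borate complex 22 (not isolated)
Conditions: B(OiPr)3 (1.5 equiv), THF, −78 °C, then n-BuLi (1.1 equiv); then H2O (pH 7)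
Reagents that add atoms: triisopropyl borate (CC(C)OB(OC(C)C)OC(C)C); water (O)
Why: Bromine–lithium exchange is faster than ortho-lithiation at −78 °C, the aryllithium is trapped at once by the borate already present, and neutral hydrolysis gives the boronic acid with the acetals intact.

Step 13
Reactants: 18 5,7-bis(methoxymethoxy)-6-[(2E,6E)-3,7,11-trimethyldodeca-2,6,10-trien-1-yl]-4H-chromen-4-one; 23 [3,5-bis(methoxymethoxy)phenyl]boronic acid
Product: 24 (2S)-2-[3,5-bis(methoxymethoxy)phenyl]-5,7-bis(methoxymethoxy)-6-[(2E,6E)-3,7,11-trimethyldodeca-2,6,10-trien-1-yl]-2,3-dihydro-4H-chromen-4-one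
Conditions: [RhCl(C2H4)2]2 (2.5 mol%), (S)-MeO-F12-BIPHEP (5.5 mol%), aq. KOH (20 mol%), toluene/H2O, 40 °C
Reagents that add atoms: none
Why: Hayashi–Miyaura rhodium-catalysed asymmetric 1,4-addition, in which the aryl–rhodium species bound to the (S)-biaryl bisphosphine inserts the C2=C3 bond of the chromone from one face and the oxa-π-allyl rhodium is hydrolysed, should set C2 as S, and the electron-poor ligand allows a temperature at which the base-sensitive flavanone should not ring-open.

Step 14
Reactants: 24 (2S)-2-[3,5-bis(methoxymethoxy)phenyl]-5,7-bis(methoxymethoxy)-6-[(2E,6E)-3,7,11-trimethyldodeca-2,6,10-trien-1-yl]-2,3-dihydro-4H-chromen-4-one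
Product: 25 (2S)-2-(3,5-dihydroxyphenyl)-5,7-dihydroxy-6-[(2E,6E)-3,7,11-trimethyldodeca-2,6,10-trien-1-yl]-2,3-dihydro-4H-chromen-4-one
Conditions: 3 M aq. HCl, MeOH, 45 °C
Reagents that add atoms: none
Why: Acid-catalysed acetal exchange with methanol removes all four MOM groups, C2 is not expected to epimerise because ring opening of flavanones needs base, and the trisubstituted olefins should survive the dilute acid.

**Compound list**

1 | phloroglucinol (benzene-1,3,5-triol) | Oc1cc(O)cc(O)c1 | starting material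
2 | 3,5-bis(methoxymethoxy)phenol | COCOc1cc(O)cc(OCOC)c1 | intermediate
3 | (2E)-3-methylpent-2-en-4-yn-1-ol | C#C/C(C)=C/CO | starting material
4 | (2E)-3-methylpenta-2,4-dien-1-ol | C=C/C(C)=C/CO | intermediate
5 | (3E)-5-bromo-3-methylpenta-1,3-diene | C=C/C(C)=C/CBr | intermediate
6 | lithium 4-lithio-3,5-bis(methoxymethoxy)phenoxide (formed in the flask) | [Li]Oc1cc(OCOC)c([Li])c(OCOC)c1 | intermediate
7 | 4-[(2E)-3-methylpenta-2,4-dien-1-yl]-3,5-bis(methoxymethoxy)phenol | C=C/C(C)=C/Cc1c(OCOC)cc(O)cc1OCOC | intermediate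
8 | 5-bromo-2-methylpent-2-ene | CC(C)=CCCBr | starting material
9 | 6-methylhept-5-en-1-yne | C#CCCC=C(C)C | intermediate
10 | [(1E)-2,6-dimethylhepta-1,5-dien-1-yl]dimethylalane (formed in the flask) | CC(C)=CCC/C(C)=C/[Al](C)C | intermediate
11 | (1E)-1-iodo-2,6-dimethylhepta-1,5-diene | CC(C)=CCC/C(C)=C/I | intermediate
12 | B-alkyl-9-BBN adduct of 7 at C5′, phenol oxygen also borylated (formed in the flask) | COCOc1cc(OB2C3CCCC2CCC3)cc(OCOC)c1C/C=C(C)/CCB1C2CCCC1CCC2 | intermediate
13 | 3,5-bis(methoxymethoxy)-4-[(2E,6E)-3,7,11-trimethyldodeca-2,6,10-trien-1-yl]phenol | CC(C)=CCC/C(C)=C/CC/C(C)=C/Cc1c(OCOC)cc(O)cc1OCOC | intermediate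
14 | 2-hydroxy-4,6-bis(methoxymethoxy)-5-[(2E,6E)-3,7,11-trimethyldodeca-2,6,10-trien-1-yl]benzaldehyde | CC(C)=CCC/C(C)=C/CC/C(C)=C/Cc1c(OCOC)cc(O)c(C=O)c1OCOC | intermediate
15 | 1-{2-hydroxy-4,6-bis(methoxymethoxy)-5-[(2E,6E)-3,7,11-trimethyldodeca-2,6,10-trien-1-yl]phenyl}prop-2-yn-1-ol (racemic) | CC(C)=CCC/C(C)=C/CC/C(C)=C/Cc1c(OCOC)cc(O)c(C(O)C#C)c1OCOC | intermediate
16 | 1-{2-hydroxy-4,6-bis(methoxymethoxy)-5-[(2E,6E)-3,7,11-trimethyldodeca-2,6,10-trien-1-yl]phenyl}prop-2-yn-1-one (formed in the flask) | CC(C)=CCC/C(C)=C/CC/C(C)=C/Cc1c(OCOC)cc(O)c(C(=O)C#C)c1OCOC | intermediate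
17 | (2E)-3-(diethylamino)-1-{2-hydroxy-4,6-bis(methoxymethoxy)-5-[(2E,6E)-3,7,11-trimethyldodeca-2,6,10-trien-1-yl]phenyl}prop-2-en-1-one (formed in the flask) | CC(C)=CCC/C(C)=C/CC/C(C)=C/Cc1c(OCOC)cc(O)c(C(=O)/C=C/N(CC)CC)c1OCOC | intermediate
18 | 5,7-bis(methoxymethoxy)-6-[(2E,6E)-3,7,11-trimethyldodeca-2,6,10-trien-1-yl]-4H-chromen-4-one | CC(C)=CCC/C(C)=C/CC/C(C)=C/Cc1c(OCOC)cc2occc(=O)c2c1OCOC | intermediate
19 | 5-bromobenzene-1,3-diol | Oc1cc(O)cc(Br)c1 | starting material
20 | 1-bromo-3,5-bis(methoxymethoxy)benzene | COCOc1cc(Br)cc(OCOC)c1 | intermediate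
21 | [3,5-bis(methoxymethoxy)phenyl]lithium (formed in the flask) | [Li]c1cc(OCOC)cc(OCOC)c1 | intermediate
22 | lithium [3,5-bis(methoxymethoxy)phenyl]tri(propan-2-yloxy)borate (formed in the flask) | [Li+].CC(C)O[B-](OC(C)C)(OC(C)C)c1cc(OCOC)cc(OCOC)c1 | intermediate
23 | [3,5-bis(methoxymethoxy)phenyl]boronic acid | OB(O)c1cc(OCOC)cc(OCOC)c1 | intermediate
24 | (2S)-2-[3,5-bis(methoxymethoxy)phenyl]-5,7-bis(methoxymethoxy)-6-[(2E,6E)-3,7,11-trimethyldodeca-2,6,10-trien-1-yl]-2,3-dihydro-4H-chromen-4-one | CC(C)=CCC/C(C)=C/CC/C(C)=C/Cc1c(OCOC)cc2c(c1OCOC)C(=O)C[C@@H](c1cc(OCOC)cc(OCOC)c1)O2 | intermediate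
25 | (2S)-2-(3,5-dihydroxyphenyl)-5,7-dihydroxy-6-[(2E,6E)-3,7,11-trimethyldodeca-2,6,10-trien-1-yl]-2,3-dihydro-4H-chromen-4-one | CC(C)=CCC/C(C)=C/CC/C(C)=C/Cc1c(O)cc2c(c1O)C(=O)C[C@@H](c1cc(O)cc(O)c1)O2 | target

**Step count and risks**

Total steps: 14. Longest linear sequence: 9 steps (steps 2, 3, 4, 7, 8, 9, 10, 13, 14; from 3 to 25).

Steps most likely to fail:

Step 7. The hydroboration of the conjugated diene may be unselective (B–H addition at the internal carbon or a second addition), or transmetalation of the O-borylated substrate may be slow enough for protodeboronation to win. The fallback makes the C5′ nucleophile from an alkyl iodide instead of by hydrometalation; it sets out from 2 and comes back at 13. Commercial tert-butyl(but-3-yn-1-yloxy)dimethylsilane would be methylaluminated (AlMe3, Cp2ZrCl2 cat.), and the alanate (n-BuLi) trapped with paraformaldehyde to give (2E)-5-[(tert-butyldimethylsilyl)oxy]-3-methylpent-2-en-1-ol F1. Appel bromination (CBr4, PPh3) would give {[(3E)-5-bromo-3-methylpent-3-en-1-yl]oxy}(tert-butyl)dimethylsilane F2. Alkylation of dilithiated 2 with F2 under the conditions of step 4 would give 4-{(2E)-5-[(tert-butyldimethylsilyl)oxy]-3-methylpent-2-en-1-yl}-3,5-bis(methoxymethoxy)phenol F3. TBAF would give 4-[(2E)-5-hydroxy-3-methylpent-2-en-1-yl]-3,5-bis(methoxymethoxy)phenol F4, and I2/PPh3/imidazole would convert only the primary alcohol into 4-[(2E)-5-iodo-3-methylpent-2-en-1-yl]-3,5-bis(methoxymethoxy)phenol F5. After deprotonation of the phenol with NaH, zinc dust (LiCl, THF) would insert to give the sodium phenoxide of the alkylzinc iodide F6, and Negishi coupling with 11 (Pd(PPh3)4, THF) would give 13.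

Step 4. The pentadienyl bromide 5 may ionise or suffer SN2′-type attack with loss of the E geometry, and the dianion may be alkylated on oxygen. The fallback builds the diene after the arylation; it sets out from 2 and comes back at 7. The same dilithiation followed by commercial prenyl bromide would give 3,5-bis(methoxymethoxy)-4-(3-methylbut-2-en-1-yl)phenol F7. SeO2 allylic oxidation (ene reaction and [2,3]-shift, selective for the E methyl group; dioxane, 80 °C) would give (2E)-4-[4-hydroxy-2,6-bis(methoxymethoxy)phenyl]-2-methylbut-2-enal F8, and Wittig methylenation with excess Ph3P=CH2 would give 7.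

Step 10. The electron-rich o-hydroxybenzylic alcohol 15 may ionise to an ortho-quinone methide, the free phenol may be oxidised on MnO2, or the ring may close 5-exo. The fallback masks the phenol and closes the ring with fluoride; it sets out from 14 and comes back at 18. TIPSCl/imidazole would give 4,6-bis(methoxymethoxy)-2-[(triisopropylsilyl)oxy]-5-[(2E,6E)-3,7,11-trimethyldodeca-2,6,10-trien-1-yl]benzaldehyde F9. Ethynylmagnesium bromide would give the propargylic alcohol 1-{4,6-bis(methoxymethoxy)-2-[(triisopropylsilyl)oxy]-5-[(2E,6E)-3,7,11-trimethyldodeca-2,6,10-trien-1-yl]phenyl}prop-2-yn-1-ol F10. Dess–Martin periodinane would give the ynone 1-{4,6-bis(methoxymethoxy)-2-[(triisopropylsilyl)oxy]-5-[(2E,6E)-3,7,11-trimethyldodeca-2,6,10-trien-1-yl]phenyl}prop-2-yn-1-one F11, and TBAF would release the phenoxide, which should close 6-endo to chromone 18.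

Further compounds
F1 | step 7 | (2E)-5-[(tert-butyldimethylsilyl)oxy]-3-methylpent-2-en-1-ol | CC(C)(C)[Si](C)(C)OCC/C(C)=C/CO
F2 | step 7 | {[(3E)-5-bromo-3-methylpent-3-en-1-yl]oxy}(tert-butyl)dimethylsilane | CC(C)(C)[Si](C)(C)OCC/C(C)=C/CBr
F3 | step 7 | 4-{(2E)-5-[(tert-butyldimethylsilyl)oxy]-3-methylpent-2-en-1-yl}-3,5-bis(methoxymethoxy)phenol | CC(C)(C)[Si](C)(C)OCC/C(C)=C/Cc1c(OCOC)cc(O)cc1OCOC
F4 | step 7 | 4-[(2E)-5-hydroxy-3-methylpent-2-en-1-yl]-3,5-bis(methoxymethoxy)phenol | OCC/C(C)=C/Cc1c(OCOC)cc(O)cc1OCOC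
F5 | step 7 | 4-[(2E)-5-iodo-3-methylpent-2-en-1-yl]-3,5-bis(methoxymethoxy)phenol | ICC/C(C)=C/Cc1c(OCOC)cc(O)cc1OCOC
F6 | step 7 | sodium 4-[(2E)-5-(iodozincio)-3-methylpent-2-en-1-yl]-3,5-bis(methoxymethoxy)phenoxide | [Na+].[O-]c1cc(OCOC)c(C/C=C(C)/CC[Zn]I)c(OCOC)c1
F7 | step 4 | 3,5-bis(methoxymethoxy)-4-(3-methylbut-2-en-1-yl)phenol | CC(C)=CCc1c(OCOC)cc(O)cc1OCOC
F8 | step 4 | (2E)-4-[4-hydroxy-2,6-bis(methoxymethoxy)phenyl]-2-methylbut-2-enal | O=C/C(C)=C/Cc1c(OCOC)cc(O)cc1OCOC
F9 | step 10 | 4,6-bis(methoxymethoxy)-2-[(triisopropylsilyl)oxy]-5-[(2E,6E)-3,7,11-trimethyldodeca-2,6,10-trien-1-yl]benzaldehyde | CC(C)=CCC/C(C)=C/CC/C(C)=C/Cc1c(OCOC)cc(O[Si](C(C)C)(C(C)C)C(C)C)c(C=O)c1OCOC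
F10 | step 10 | 1-{4,6-bis(methoxymethoxy)-2-[(triisopropylsilyl)oxy]-5-[(2E,6E)-3,7,11-trimethyldodeca-2,6,10-trien-1-yl]phenyl}prop-2-yn-1-ol | CC(C)=CCC/C(C)=C/CC/C(C)=C/Cc1c(OCOC)cc(O[Si](C(C)C)(C(C)C)C(C)C)c(C(O)C#C)c1OCOC
F11 | step 10 | 1-{4,6-bis(methoxymethoxy)-2-[(triisopropylsilyl)oxy]-5-[(2E,6E)-3,7,11-trimethyldodeca-2,6,10-trien-1-yl]phenyl}prop-2-yn-1-one | CC(C)=CCC/C(C)=C/CC/C(C)=C/Cc1c(OCOC)cc(O[Si](C(C)C)(C(C)C)C(C)C)c(C(=O)C#C)c1OCOC
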